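**Retrosynthetic overview**

1. The target is the bis-angelate of a tricyclo[5.4.0.0(2,8)]undec-9-en-11-one diol; the two esters go on late and the enone is unmasked last from a C11 silyl ether and a C9 exocyclic methylene.
2. Key disconnection: the C6–C7 bond between the quaternary ring carbon C6 (CH3, CH2O) and the cyclobutane CH C7. Forward, an epoxide-opening radical cyclisation onto a cyclobutanone tosylhydrazone closes the seven-membered ring and leaves C7–H.
3. Enabling feature: the seven-membered ring (C1–C7) spans the two one-carbon bridges C2 and C7 of the bicyclo[3.1.1]heptane, which sit 1,3 across the cyclobutane and point at each other; its C5(O)–C6(CH3)(CH2O) unit is the retron of an (E)-2-methyl-2,3-epoxy alcohol. The whole C15 skeleton is therefore an (E,E)-farnesyl chain folded C1–C6/C2–C7 and C1–C11 (farnesane numbering).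
4. Second disconnection: cyclobutane and six-membered ring together by intramolecular vinylketene–alkene [2+2] of a 5-silyloxyfarnesoyl chloride. Its C5 stereocentre, from an asymmetric vinylogous Mukaiyama aldol on an 8-silyloxygeranial, fixes the absolute configuration of the core.
5. Ring order: cyclobutane and six-membered ring in one step (step 9), seven-membered ring last (step 13).

Key step: step 13

Remark on the chemistry: tricycles are numbered as tricyclo[5.4.0.0(2,8)]undecane (C1 bridgehead next to C11, C2 methyl-bearing bridge, C5 carbinol, C6 quaternary, C7 cyclobutane CH, C8 bridgehead next to C9); hydrazone 16 is an E/Z mixture about C=N and ketene acetal 7 is taken as the 1Z isomer, neither geometry reaching the product; Si-face addition is assumed for the (S,S)-bisphosphoramide in step 6, the antipodal catalyst being used if the sense proves opposite.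

**Route**

Step 1
Reactants: 1 geranyl acetate
Product: 2 (2E,6E)-8-hydroxy-3,7-dimethylocta-2,6-dien-1-yl acetate
Conditions: SeO2 (cat.), t-BuOOH, salicylic acid (cat.), CH2Cl2, rt
Reagents that add atoms: tert-butyl hydroperoxide, CC(C)(C)OO (net oxygen source, relayed by catalytic SeO2)
Why: SeO2 allylic hydroxylation (ene reaction, then [2,3]-sigmatropic shift) should be selective for the (E)-methyl group of the electron-richer trisubstituted alkene remote from the acetate.

Step 2
Reactants: 2 (2E,6E)-8-hydroxy-3,7-dimethylocta-2,6-dien-1-yl acetate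
Product: 3 (2E,6E)-8-[(tert-butyldimethylsilyl)oxy]-3,7-dimethylocta-2,6-dien-1-yl acetate
Conditions: TBSCl, imidazole, DMF, 0 °C to rt
Reagents that add atoms: tert-butyldimethylsilyl chloride, CC(C)(C)[Si](C)(C)Cl
Why: Standard silyl ether formation on the primary allylic alcohol leaves the acetate untouched.

Step 3
Reactants: 3 (2E,6E)-8-[(tert-butyldimethylsilyl)oxy]-3,7-dimethylocta-2,6-dien-1-yl acetate
Product: 4 (2E,6E)-8-[(tert-butyldimethylsilyl)oxy]-3,7-dimethylocta-2,6-dien-1-ol
Conditions: K2CO3 (cat.), MeOH, 0 °C to rt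
Reagents that add atoms: none
Why: Base-catalysed transesterification removes the acetate while the silyl ether is stable.

Step 4
Reactants: 4 (2E,6E)-8-[(tert-butyldimethylsilyl)oxy]-3,7-dimethylocta-2,6-dien-1-ol
Product: 5 (2E,6E)-8-[(tert-butyldimethylsilyl)oxy]-3,7-dimethylocta-2,6-dienal
Conditions: MnO2, CH2Cl2, rt
Reagents that add atoms: none
Why: MnO2 oxidises the allylic alcohol to the enal without E/Z isomerisation or over-oxidation.

Step 5
Reactants: 6 ethyl 3-methylbut-2-enoate
Product: 7 (1Z)-1-[(tert-butyldimethylsilyl)oxy]-1-ethoxy-3-methylbuta-1,3-diene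
Conditions: LiN(i-Pr)2, THF, −78 °C; TBSCl, DMPU, −78 °C to rt
Reagents that add atoms: tert-butyldimethylsilyl chloride, CC(C)(C)[Si](C)(C)Cl
Why: Kinetic γ-deprotonation gives the lithium dienolate, which is O-silylated to the silyl dienol ether.

Step 6
Reactants: 5 (2E,6E)-8-[(tert-butyldimethylsilyl)oxy]-3,7-dimethylocta-2,6-dienal; 7 (1Z)-1-[(tert-butyldimethylsilyl)oxy]-1-ethoxy-3-methylbuta-1,3-diene
Product: 8 ethyl (2E,5S,6E,10E)-12-[(tert-butyldimethylsilyl)oxy]-5-hydroxy-3,7,11-trimethyldodeca-2,6,10-trienoate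
Conditions: SiCl4, (S,S)-binaphthyldiamine-derived bisphosphoramide (5 mol%), i-Pr2NEt (10 mol%), CH2Cl2, −78 °C; sat. aq. NaHCO3
Reagents that add atoms: none
Why: The vinylogous Mukaiyama aldol addition under Lewis-base-activated SiCl4 is γ-selective for ester-derived silyl dienol ethers and gives the (2E)-enoate; the C5 stereocentre is set by the chiral bisphosphoramide-bound trichlorosilyl cation (catalyst control, Si-face addition to the enal).

Step 7
Reactants: 8 ethyl (2E,5S,6E,10E)-12-[(tert-butyldimethylsilyl)oxy]-5-hydroxy-3,7,11-trimethyldodeca-2,6,10-trienoate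
Product: 9 ethyl (2E,5S,6E,10E)-12-[(tert-butyldimethylsilyl)oxy]-3,7,11-trimethyl-5-[(triisopropylsilyl)oxy]dodeca-2,6,10-trienoate
Conditions: TIPSOTf, 2,6-lutidine, CH2Cl2, −78 to 0 °C
Reagents that add atoms: triisopropylsilyl trifluoromethanesulfonate, CC(C)[Si](C(C)C)(C(C)C)OS(=O)(=O)C(F)(F)F
Why: Silylation with the triflate protects the secondary allylic alcohol as an ether that outlasts the primary TBS group later.

Step 8
Reactants: 9 ethyl (2E,5S,6E,10E)-12-[(tert-butyldimethylsilyl)oxy]-3,7,11-trimethyl-5-[(triisopropylsilyl)oxy]dodeca-2,6,10-trienoate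
Product: 10 (2E,5S,6E,10E)-12-[(tert-butyldimethylsilyl)oxy]-3,7,11-trimethyl-5-[(triisopropylsilyl)oxy]dodeca-2,6,10-trienoic acid
Conditions: LiOH, THF/MeOH/H2O, 40 °C; then aq. HCl to pH 4, 0 °C
Reagents that add atoms: lithium hydroxide, [Li+].[OH-]
Why: Saponification of the conjugated ester should proceed without touching either silyl ether.

Step 9
Reactants: 10 (2E,5S,6E,10E)-12-[(tert-butyldimethylsilyl)oxy]-3,7,11-trimethyl-5-[(triisopropylsilyl)oxy]dodeca-2,6,10-trienoic acid
Product: 13 (1R,4S,5R,7R)-7-methyl-2-methylidene-7-[(3E)-4-methyl-5-[(tert-butyldimethylsilyl)oxy]pent-3-en-1-yl]-4-[(triisopropylsilyl)oxy]bicyclo[3.1.1]heptan-6-one, via acid chloride 11 (not isolated), via vinylketene 12 (not isolated)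
Conditions: 1-chloro-N,N,2-trimethylprop-1-en-1-amine, CH2Cl2, 0 °C to rt; then slow addition to Et3N, toluene, reflux, high dilution
Reagents that add atoms: none
Why: Dehydrochlorination of 11 at the methyl group syn to the carbonyl gives vinylketene 12, whose intramolecular ketene–alkene [2+2] cycloaddition (the reaction type known for geranoyl- and farnesoyl-derived vinylketenes) joins the ketene carbon to the less substituted alkene carbon and closes the cyclobutane and the six-membered ring together; the (6E) geometry places the C7 methyl syn to the three-carbon bridge and the side chain towards the carbonyl bridge, and allylic 1,3-strain between the alkene methyl and the silyloxy-bearing carbon (its C–H in the alkene plane) makes the ketene add to the face anti to OTIPS, so the (5S) centre sets the three new ring stereocentres.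

Step 10
Reactants: 13 (1R,4S,5R,7R)-7-methyl-2-methylidene-7-[(3E)-4-methyl-5-[(tert-butyldimethylsilyl)oxy]pent-3-en-1-yl]-4-[(triisopropylsilyl)oxy]bicyclo[3.1.1]heptan-6-one
Product: 14 (1R,4S,5R,7R)-7-[(3E)-5-hydroxy-4-methylpent-3-en-1-yl]-7-methyl-2-methylidene-4-[(triisopropylsilyl)oxy]bicyclo[3.1.1]heptan-6-one
Conditions: HF·pyridine, pyridine, THF, 0 °C
Reagents that add atoms: none
Why: Buffered fluoride desilylation should cleave the unhindered primary allylic TBS ether much faster than the hindered secondary TIPS ether.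

Step 11
Reactants: 14 (1R,4S,5R,7R)-7-[(3E)-5-hydroxy-4-methylpent-3-en-1-yl]-7-methyl-2-methylidene-4-[(triisopropylsilyl)oxy]bicyclo[3.1.1]heptan-6-one
Product: 15 (1R,4S,5R,7R)-7-{2-[(2R,3R)-3-(hydroxymethyl)-3-methyloxiran-2-yl]ethyl}-7-methyl-2-methylidene-4-[(triisopropylsilyl)oxy]bicyclo[3.1.1]heptan-6-one
Conditions: Ti(OiPr)4 (10 mol%), D-(−)-diethyl tartrate (12 mol%), t-BuOOH, 4 Å MS, CH2Cl2, −20 °C
Reagents that add atoms: tert-butyl hydroperoxide, CC(C)(C)OO
Why: Sharpless asymmetric epoxidation of the (E)-2-methyl allylic alcohol gives the (2R,3R)-epoxide under reagent control by the tartrate, independent of the remote ring stereocentres, and fixes the future C5–O centre.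

Step 12
Reactants: 15 (1R,4S,5R,7R)-7-{2-[(2R,3R)-3-(hydroxymethyl)-3-methyloxiran-2-yl]ethyl}-7-methyl-2-methylidene-4-[(triisopropylsilyl)oxy]bicyclo[3.1.1]heptan-6-one
Product: 16 N′-tosylhydrazone of 15 at the cyclobutanone carbonyl (E/Z mixture)
Conditions: TsNHNH2 (1.05 equiv), 4 Å MS, THF, rt
Reagents that add atoms: 4-methylbenzenesulfonohydrazide, Cc1ccc(cc1)S(=O)(=O)NN
Why: Condensation to the sulfonylhydrazone should be fast at the strained, non-enolisable cyclobutanone and leave the epoxy alcohol intact under neutral conditions.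

Step 13
Reactants: 16 N′-tosylhydrazone of 15 at the cyclobutanone carbonyl
Product: 18 (1R,2R,5R,6S,7S,8R,11S)-6-(hydroxymethyl)-2,6-dimethyl-9-methylidene-11-[(triisopropylsilyl)oxy]tricyclo[5.4.0.0(2,8)]undecan-5-ol, via tricyclic tosylhydrazide 17 (not isolated)
Conditions: Cp2TiCl2 (2.5 equiv), Mn dust, THF, rt, slow addition of 16 at high dilution; then MeOH, K2CO3, 50 °C
Reagents that add atoms: none
Why: Proposed new method: Cp2TiCl (trivalent titanium) should open the epoxide at the tertiary carbon by single-electron transfer to give a β-titanoxy tertiary radical that adds 7-exo-trig to the C=N carbon of the cyclobutanone tosylhydrazone, the hydrazinyl radical being reduced by a second Cp2TiCl; on warming with K2CO3/MeOH the N-alkyl-N′-tosylhydrazide 17 loses sulfinate and then N2, leaving C–H at the former carbonyl carbon. The closest known reaction types are titanocene-mediated radical cyclisations of epoxides (including trisubstituted 2,3-epoxy alcohols) onto ketone, aldehyde and nitrile acceptors, and radical addition to sulfonylhydrazones followed by loss of sulfinate and N2 as a reductive C–C coupling; their combination is new. The seven-membered ring closes in the 7-exo mode because the chain on the quaternary one-carbon bridge and the C=N carbon sit 1,3 across the cyclobutane and point at each other. The new cyclobutane CH centre can only form with the C–C bond on the face turned towards the other one-carbon bridge (tether control); the quaternary centre is set by a chair-like transition state in which the titanoxy group on the adjacent carbinol carbon (fixed in step 11) and the titanoxymethyl group are both pseudo-equatorial, placing CH2OH trans and CH3 cis to the ring C–O. The step needs regioselective epoxide opening (secured by the tertiary radical), cyclisation faster than hydrogen abstraction or disproportionation (favoured by the proximity of radical and acceptor, slow addition and dilution) and tolerance of the free hydroxyl, silyl ether and 1,1-disubstituted alkene, all inert to Cp2TiCl.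

Step 14
Reactants: 18 (1R,2R,5R,6S,7S,8R,11S)-6-(hydroxymethyl)-2,6-dimethyl-9-methylidene-11-[(triisopropylsilyl)oxy]tricyclo[5.4.0.0(2,8)]undecan-5-ol; 19 angelic acid [(2Z)-2-methylbut-2-enoic acid], two equivalents of which are incorporated
Product: 21 (1R,2R,5R,6S,7S,8R,11S)-6-[(angeloyloxy)methyl]-2,6-dimethyl-9-methylidene-11-[(triisopropylsilyl)oxy]tricyclo[5.4.0.0(2,8)]undecan-5-yl angelate, via mixed anhydride 20 (not isolated)
Conditions: 19 (3 equiv), 2,4,6-trichlorobenzoyl chloride (3 equiv), Et3N, toluene, rt; then 18, toluene, 80 °C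
Reagents that add atoms: angelic acid (the second equivalent of 19, for the second ester), C/C=C(/C)C(=O)O
Why: Yamaguchi-type esterification through the trichlorobenzoyl mixed anhydride, used in excess so that both the primary and the secondary hydroxyl are acylated, introduces the two angelates without a nucleophilic catalyst, which should avoid Z-to-E isomerisation to the tiglate.

Step 15
Reactants: 21 (1R,2R,5R,6S,7S,8R,11S)-6-[(angeloyloxy)methyl]-2,6-dimethyl-9-methylidene-11-[(triisopropylsilyl)oxy]tricyclo[5.4.0.0(2,8)]undecan-5-yl angelate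
Product: 22 (1R,2R,5R,6S,7S,8R,11S)-6-[(angeloyloxy)methyl]-11-hydroxy-2,6-dimethyl-9-methylidenetricyclo[5.4.0.0(2,8)]undecan-5-yl angelate
Conditions: HF·pyridine, THF, 0 °C to rt
Reagents that add atoms: none
Why: Acidic fluoride desilylation frees the C11 alcohol under conditions that neither cleave nor isomerise the angelates.

Step 16
Reactants: 22 (1R,2R,5R,6S,7S,8R,11S)-6-[(angeloyloxy)methyl]-11-hydroxy-2,6-dimethyl-9-methylidenetricyclo[5.4.0.0(2,8)]undecan-5-yl angelate
Product: 23 (1R,2R,5R,6S,7S,8R)-6-[(angeloyloxy)methyl]-2,6-dimethyl-9-methylidene-11-oxotricyclo[5.4.0.0(2,8)]undecan-5-yl angelate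
Conditions: Dess–Martin periodinane, CH2Cl2, 0 °C to rt
Reagents that add atoms: none
Why: Dess–Martin oxidation converts the secondary alcohol to the ketone under near-neutral conditions compatible with the esters.

Step 17
Reactants: 23 (1R,2R,5R,6S,7S,8R)-6-[(angeloyloxy)methyl]-2,6-dimethyl-9-methylidene-11-oxotricyclo[5.4.0.0(2,8)]undecan-5-yl angelate
Product: 24 the target, (1R,2R,5R,6S,7S,8R)-6-[(angeloyloxy)methyl]-2,6,9-trimethyl-11-oxotricyclo[5.4.0.0(2,8)]undec-9-en-5-yl angelate
Conditions: DBU (0.1 equiv), CH2Cl2, 0 °C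
Reagents that add atoms: none
Why: Base-catalysed isomerisation through the dienolate moves the exocyclic alkene into conjugation to give the thermodynamically favoured enone; no stereocentre is affected because both bridgeheads are non-enolisable.

**Compound list**

1 | geranyl acetate | CC(C)=CCC/C(C)=C/COC(C)=O | starting material
2 | (2E,6E)-8-hydroxy-3,7-dimethylocta-2,6-dien-1-yl acetate | OC/C(C)=C/CC/C(C)=C/COC(C)=O | intermediate
3 | (2E,6E)-8-[(tert-butyldimethylsilyl)oxy]-3,7-dimethylocta-2,6-dien-1-yl acetate | CC(C)(C)[Si](C)(C)OC/C(C)=C/CC/C(C)=C/COC(C)=O | intermediate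
4 | (2E,6E)-8-[(tert-butyldimethylsilyl)oxy]-3,7-dimethylocta-2,6-dien-1-ol | CC(C)(C)[Si](C)(C)OC/C(C)=C/CC/C(C)=C/CO | intermediate
5 | (2E,6E)-8-[(tert-butyldimethylsilyl)oxy]-3,7-dimethylocta-2,6-dienal | CC(C)(C)[Si](C)(C)OC/C(C)=C/CC/C(C)=C/C=O | intermediate
6 | ethyl 3-methylbut-2-enoate | CCOC(=O)C=C(C)C | starting material
7 | (1Z)-1-[(tert-butyldimethylsilyl)oxy]-1-ethoxy-3-methylbuta-1,3-diene | CCO/C(O[Si](C)(C)C(C)(C)C)=C/C(C)=C | intermediate
8 | ethyl (2E,5S,6E,10E)-12-[(tert-butyldimethylsilyl)oxy]-5-hydroxy-3,7,11-trimethyldodeca-2,6,10-trienoate | CCOC(=O)/C=C(\C)C[C@H](O)/C=C(\C)CC/C=C(\C)CO[Si](C)(C)C(C)(C)C | intermediate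
9 | 5-O-triisopropylsilyl ether of 8 | CCOC(=O)/C=C(\C)C[C@H](O[Si](C(C)C)(C(C)C)C(C)C)/C=C(\C)CC/C=C(\C)CO[Si](C)(C)C(C)(C)C | intermediate
10 | carboxylic acid from 9 | OC(=O)/C=C(\C)C[C@H](O[Si](C(C)C)(C(C)C)C(C)C)/C=C(\C)CC/C=C(\C)CO[Si](C)(C)C(C)(C)C | intermediate
11 | acid chloride of 10 | ClC(=O)/C=C(\C)C[C@H](O[Si](C(C)C)(C(C)C)C(C)C)/C=C(\C)CC/C=C(\C)CO[Si](C)(C)C(C)(C)C | intermediate
12 | (5S,6E,10E)-12-[(tert-butyldimethylsilyl)oxy]-7,11-dimethyl-3-methylidene-5-[(triisopropylsilyl)oxy]dodeca-1,6,10-trien-1-one (vinylketene) | O=C=CC(=C)C[C@H](O[Si](C(C)C)(C(C)C)C(C)C)/C=C(\C)CC/C=C(\C)CO[Si](C)(C)C(C)(C)C | intermediate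
13 | (1R,4S,5R,7R)-bicyclo[3.1.1]heptan-6-one; C7 methyl syn to the C2–C4 bridge, side chain towards C6, OTIPS on the C6 side | O=C1[C@H]2[C@@H](O[Si](C(C)C)(C(C)C)C(C)C)CC(=C)[C@@H]1[C@@]2(C)CC/C=C(\C)CO[Si](C)(C)C(C)(C)C | intermediate
14 | primary allylic alcohol from 13 | O=C1[C@H]2[C@@H](O[Si](C(C)C)(C(C)C)C(C)C)CC(=C)[C@@H]1[C@@]2(C)CC/C=C(\C)CO | intermediate
15 | (2R,3R)-epoxy alcohol from 14 | O=C1[C@H]2[C@@H](O[Si](C(C)C)(C(C)C)C(C)C)CC(=C)[C@@H]1[C@@]2(C)CC[C@H]3O[C@]3(C)CO | intermediate
16 | N′-tosylhydrazone of 15 (C=N geometry unspecified) | Cc1ccc(cc1)S(=O)(=O)NN=C1[C@H]2[C@@H](O[Si](C(C)C)(C(C)C)C(C)C)CC(=C)[C@@H]1[C@@]2(C)CC[C@H]3O[C@]3(C)CO | intermediate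
17 | tricyclic N-alkyl-N′-tosylhydrazide; hydrazide nitrogen on C7 on the face towards the three-carbon bridge | OC[C@]1(C)[C@]2(NNS(=O)(=O)c3ccc(C)cc3)[C@H]4[C@@H](O[Si](C(C)C)(C(C)C)C(C)C)CC(=C)[C@@H]2[C@@]4(C)CC[C@H]1O | intermediate
18 | (1R,2R,5R,6S,7S,8R,11S)-tricyclic diol; C5–OH cis to C6–CH3, CH2OH trans | OC[C@]1(C)[C@@H]2[C@H]3[C@@H](O[Si](C(C)C)(C(C)C)C(C)C)CC(=C)[C@@H]2[C@@]3(C)CC[C@H]1O | intermediate
19 | angelic acid, (2Z)-2-methylbut-2-enoic acid | C/C=C(/C)C(=O)O | starting material
20 | angelic 2,4,6-trichlorobenzoic anhydride | C/C=C(/C)C(=O)OC(=O)c1c(Cl)cc(Cl)cc1Cl | intermediate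
21 | bis-angelate of 18 | C/C=C(/C)C(=O)OC[C@]1(C)[C@@H]2[C@H]3[C@@H](O[Si](C(C)C)(C(C)C)C(C)C)CC(=C)[C@@H]2[C@@]3(C)CC[C@H]1OC(=O)/C(C)=C\C | intermediate
22 | C11 alcohol from 21 | C/C=C(/C)C(=O)OC[C@]1(C)[C@@H]2[C@H]3[C@@H](O)CC(=C)[C@@H]2[C@@]3(C)CC[C@H]1OC(=O)/C(C)=C\C | intermediate
23 | 9-methylidene-11-ketone from 22 | C/C=C(/C)C(=O)OC[C@]1(C)[C@@H]2[C@H]3C(=O)CC(=C)[C@@H]2[C@@]3(C)CC[C@H]1OC(=O)/C(C)=C\C | intermediate
24 | target, (1R,2R,5R,6S,7S,8R)-6-[(angeloyloxy)methyl]-2,6,9-trimethyl-11-oxotricyclo[5.4.0.0(2,8)]undec-9-en-5-yl angelate | C/C=C(/C)C(=O)OC[C@]1(C)[C@@H]2[C@H]3C(=O)C=C(C)[C@@H]2[C@@]3(C)CC[C@H]1OC(=O)/C(C)=C\C | target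

**Step count and risks**

Total: 17 steps. Longest linear sequence: 16 steps (steps 1–4 and 6–17).

Steps most likely to fail:

1. Step 13 (the step proposed as new chemistry). The tertiary radical may be quenched by hydrogen abstraction or disproportionation before it reaches the hindered C=N carbon, whose pyramidalisation brings the nitrogen 1,3-syn to the C11 silyloxy group; collapse of the hydrazide may also be sluggish. The fallback uses known chemistry, sets out from epoxy ketone 15 and returns at diol 18. Treating 15 with Cp2TiCl (Cp2TiCl2, Mn, THF) should effect the established reductive epoxide–ketone radical cyclisation onto the titanium-bound cyclobutanone carbonyl and give the tertiary cyclobutanol triol F1. Acetylation of the primary and secondary hydroxyls (Ac2O, pyridine) gives the diacetate F2, and acylation of the remaining tertiary hydroxyl with methyl chlorooxoacetate (DMAP, pyridine) gives the methyl oxalate F3. Radical deoxygenation with Bu3SnH/AIBN in refluxing toluene gives the deoxygenated diacetate F4, hydrogen being deliverable only to the face turned to the three-carbon bridge, and K2CO3/MeOH returns 18.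

2. Step 9. Dehydrochlorination at reflux may occur at C4 instead of the methyl group, with elimination or oligomerisation of the ketene, and the temperature may erode facial discrimination. The fallback generates the same ketene without base at room temperature; it sets out from aldehyde 5 and returns at ketone 13. Catalytic asymmetric Nozaki–Hiyama–Kishi 2-(ethoxycarbonyl)allylation of 5 with ethyl 2-(bromomethyl)acrylate (CrCl2 (divalent chromium), chiral bis(oxazolinyl)carbazole ligand, Mn, TMSCl) should give the (5S)-α-methylene-γ-butyrolactone F5. Lactone opening with LiOH, bis-silylation with TIPSOTf/2,6-lutidine and mild hydrolysis of the silyl ester give the 2-methylene-4-silyloxy acid F6. Activation with 1-chloro-N,N,2-trimethylprop-1-en-1-amine and treatment with TMSCHN2 give the diazoketone F7, and photochemical Wolff rearrangement of F7 in toluene produces vinylketene 12, which cyclises to 13.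

3. Step 14. Angelate may isomerise to tiglate during activation, or acylation of the secondary hydroxyl next to the quaternary carbon may stall. The fallback builds the (Z)-alkenes on the molecule; it sets out from diol 18 and returns at bis-angelate 21. Esterification of both hydroxyls with 2-[bis(2,2,2-trifluoroethoxy)phosphoryl]propanoic acid (EDC, DMAP, CH2Cl2) gives the bis(phosphonopropionate) F8, and Still–Gennari olefination (KN(SiMe3)2, 18-crown-6, acetaldehyde, THF, −78 °C) should convert both into (Z)-2-methylbut-2-enoates, giving 21.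

**Further compounds**

F1 | step 13 | 7-hydroxy analogue of 18 (tertiary cyclobutanol triol) | OC[C@]1(C)[C@]2(O)[C@H]3[C@@H](O[Si](C(C)C)(C(C)C)C(C)C)CC(=C)[C@@H]2[C@@]3(C)CC[C@H]1O
F2 | step 13 | diacetate of F1 at the primary and secondary hydroxyls | CC(=O)OC[C@]1(C)[C@]2(O)[C@H]3[C@@H](O[Si](C(C)C)(C(C)C)C(C)C)CC(=C)[C@@H]2[C@@]3(C)CC[C@H]1OC(C)=O
F3 | step 13 | methyl oxalate of F2 at the tertiary hydroxyl | CC(=O)OC[C@]1(C)[C@]2(OC(=O)C(=O)OC)[C@H]3[C@@H](O[Si](C(C)C)(C(C)C)C(C)C)CC(=C)[C@@H]2[C@@]3(C)CC[C@H]1OC(C)=O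
F4 | step 13 | diacetate of 18 | CC(=O)OC[C@]1(C)[C@@H]2[C@H]3[C@@H](O[Si](C(C)C)(C(C)C)C(C)C)CC(=C)[C@@H]2[C@@]3(C)CC[C@H]1OC(C)=O
F5 | step 9 | (5S)-5-[(1E,5E)-7-[(tert-butyldimethylsilyl)oxy]-2,6-dimethylhepta-1,5-dien-1-yl]-3-methylideneoxolan-2-one | C=C1C[C@H](OC1=O)/C=C(\C)CC/C=C(\C)CO[Si](C)(C)C(C)(C)C
F6 | step 9 | (4S,5E,9E)-11-[(tert-butyldimethylsilyl)oxy]-6,10-dimethyl-2-methylidene-4-[(triisopropylsilyl)oxy]undeca-5,9-dienoic acid | OC(=O)C(=C)C[C@H](O[Si](C(C)C)(C(C)C)C(C)C)/C=C(\C)CC/C=C(\C)CO[Si](C)(C)C(C)(C)C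
F7 | step 9 | diazomethyl ketone of F6 | [N-]=[N+]=CC(=O)C(=C)C[C@H](O[Si](C(C)C)(C(C)C)C(C)C)/C=C(\C)CC/C=C(\C)CO[Si](C)(C)C(C)(C)C
F8 | step 14 | bis{2-[bis(2,2,2-trifluoroethoxy)phosphoryl]propanoate} of 18 (epimeric at both phosphonate α-carbons) | CC(C(=O)OC[C@]1(C)[C@@H]2[C@H]3[C@@H](O[Si](C(C)C)(C(C)C)C(C)C)CC(=C)[C@@H]2[C@@]3(C)CC[C@H]1OC(=O)C(C)P(=O)(OCC(F)(F)F)OCC(F)(F)F)P(=O)(OCC(F)(F)F)OCC(F)(F)F
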